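**Retrosynthetic overview**
1. Target 18 ⇐ acetylation of 17 ⇐ second epoxy‑allylsilane bicyclization (rings A′/B′, natural C9′) of polyene 16.
2. 16 ⇐ C12–C9′ bond by one‑pot silylmethylcupration of alkyne 7 and alkylation with keto iodide 14 (ketone decalin already in place).
3. 14 ⇐ first bicyclization (rings A/B, 9‑epi) of allylsilane 12, whose olefin geometry (C7 cis to C11) comes from a directed syn‑silylmethylmagnesiation of homopropargylic alcohol 9 (new step).
4. Both halves ⇐ one alkyne 7 ⇐ (S)‑6,7‑epoxygeranyl bromide 5 ⇐ geranyl acetate 1 by organocatalytic Shi epoxidation, the only source of chirality.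
5. Ring order: A/B of the ketone half first, then A′/B′ of the acetate half.

Assumption: the SMILES is taken literally, so the ketone decalin is 9‑epi (H‑9 β, side chain α, trans to the angular methyl) and the acetate decalin has the usual α‑onocerin configuration; terpenoid numbering is used, with primed locants for the acetate half.

**Step 1**
Reactants: 1 geranyl acetate
Product: 2 (S)-6,7-epoxygeranyl acetate
Conditions: ent‑Shi ketone (1,2:4,5‑di‑O‑isopropylidene‑β‑L‑erythro‑2,3‑hexodiulo‑2,6‑pyranose, 30 mol%), Oxone (2KHSO5·KHSO4·K2SO4), K2CO3, Bu4NHSO4 (cat.), MeCN–CH2(OMe)2/aq. Na2B4O7–Na2EDTA buffer (pH 10.5), 0 °C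
Reagents that add atoms: Oxone, active component potassium peroxymonosulfate KHSO5, [K+].[O-]S(=O)(=O)OO
Why: Shi asymmetric epoxidation, in which the chiral dioxirane attacks the electron‑rich 6,7‑olefin through a spiro transition state (the 2,3‑olefin is deactivated by the allylic acetate) and the L‑series ketone gives the (S)‑epoxide that becomes the 3β‑oxygenated C3/C3′ of both decalins.

**Step 2**
Reactants: 2 (S)-6,7-epoxygeranyl acetate
Product: 3 (S)-6,7-epoxygeraniol
Conditions: K2CO3 (0.2 equiv), MeOH, 0 °C → rt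
Reagents that add atoms: none
Why: Base‑catalysed transesterification (Zemplén type) removes the acetate without opening the trisubstituted epoxide.

**Step 3**
Reactants: 3 (S)-6,7-epoxygeraniol
Product: 5 (S)-6,7-epoxygeranyl bromide, via epoxygeranyl mesylate 4 (not isolated)
Conditions: MsCl, Et3N, THF, −40 °C; then LiBr, THF, 0 °C
Reagents that add atoms: methanesulfonyl chloride CS(=O)(=O)Cl (carried by intermediate 4 only); LiBr [Li+].[Br-]
Why: Mesylation followed by SN2 displacement with bromide at low temperature keeps the E‑olefin and the epoxide intact.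

**Step 4**
Reactants: 5 (S)-6,7-epoxygeranyl bromide
Product: 7 (S,E)-9,10-epoxy-6,10-dimethylundec-5-en-1-yne, via silylalkyne 6 (not isolated)
Conditions: 1‑(trimethylsilyl)propyne, n‑BuLi, THF, −78 °C; add 5, −78 → 0 °C; then K2CO3 (cat.), MeOH, rt
Reagents that add atoms: 1-(trimethylsilyl)propyne CC#C[Si](C)(C)C
Why: Corey–Kirst propargylation, in which the silyl‑blocked propargyllithium displaces the primary allylic bromide in an SN2 sense (no allene, no SN2′) and methanolysis of the C–Si bond releases the terminal alkyne.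

**Step 5**
Reactants: 7 (S,E)-9,10-epoxy-6,10-dimethylundec-5-en-1-yne
Product: 9 (S,E)-11,12-epoxy-8,12-dimethyltridec-7-en-3-yn-1-ol, via lithium acetylide 8 (not isolated)
Conditions: n‑BuLi, THF, −78 °C; ethylene oxide (excess), HMPA, −78 °C → rt; aqueous work‑up
Reagents that add atoms: n-butyllithium CCCC[Li] (lithium of intermediate 8 only); ethylene oxide C1CO1
Why: Acetylide opening of ethylene oxide in a polar aprotic medium (no BF3, so the internal trisubstituted epoxide is not activated) adds C11–C12 and the hydroxyl that directs step 6.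

**Step 6**
Reactants: 9 (S,E)-11,12-epoxy-8,12-dimethyltridec-7-en-3-yn-1-ol
Product: 10 (S,3E,7E)-11,12-epoxy-8,12-dimethyl-4-[(trimethylsilyl)methyl]trideca-3,7-dien-1-ol (chain carbons C‑2 and C‑5 cis across C3=C4; E only because silicon outranks carbon)
Conditions: Me3SiCH2MgCl (4 equiv), Fe(acac)3 (15 mol%), THF, −78 → 0 °C; aq. NH4Cl
Reagents that add atoms: (trimethylsilyl)methylmagnesium chloride C[Si](C)(C)C[Mg]Cl
Why: Proposed new method: iron‑catalysed, alkoxide‑directed syn‑silylmethylmagnesiation of a homopropargylic alcohol, in which the magnesium alkoxide steers the organoiron species so that CH2SiMe3 adds to the distal alkyne carbon (C8, forming C8–C26) and magnesium sits on C9 in a five‑membered oxa‑magnesacycle, so protonation leaves C7 and C11 cis (the geometry later transferred to C9); Me3SiCH2, like Me and Ph, has no β‑hydrogen, so β‑hydride pathways cannot compete; the closest known reaction is the Fe(acac)3‑catalysed carbomagnesiation of propargylic and homopropargylic alcohols with MeMgBr.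

**Step 7**
Reactants: 10 (S,3E,7E)-11,12-epoxy-8,12-dimethyl-4-[(trimethylsilyl)methyl]trideca-3,7-dien-1-ol
Product: 12 (S,3E,7E)-11,12-epoxy-1-iodo-8,12-dimethyl-4-[(trimethylsilyl)methyl]trideca-3,7-diene, via homoallylic mesylate 11 (not isolated)
Conditions: MsCl, Et3N, CH2Cl2, −20 °C; then NaI, acetone, 40 °C
Reagents that add atoms: methanesulfonyl chloride CS(=O)(=O)Cl (carried by intermediate 11 only); NaI [Na+].[I-]
Why: Mesylation and Finkelstein displacement give the primary iodide under neutral conditions that the epoxide and the allylsilane tolerate.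

**Step 8**
Reactants: 12 (S,3E,7E)-11,12-epoxy-1-iodo-8,12-dimethyl-4-[(trimethylsilyl)methyl]trideca-3,7-diene
Product: 13 (2S,4aR,5R,8aR)-5-(2-iodoethyl)-1,1,4a-trimethyl-6-methylidenedecahydronaphthalen-2-ol (3β‑OH, 5α‑H, 10β‑Me, 9β‑H, iodoethyl α)
Conditions: MeAlCl2 (1.5 equiv), CH2Cl2, −94 → −78 °C; aqueous work‑up
Reagents that add atoms: none
Why: Lewis‑acid‑initiated epoxy‑polyene bicyclization with allylsilane termination (Stork–Eschenmoser chair–chair course): anti opening of the (S)‑epoxide gives 3β‑OH, the E C5=C10 olefin gives the trans fusion (5α‑H, 10β‑Me), the C9 substituent cis to C7 (the iodoethyl arm) becomes axial, i.e. α (H‑9 β), and loss of the silyl group fixes the exocyclic 8(26)‑olefin.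

**Step 9**
Reactants: 13 (2S,4aR,5R,8aR)-5-(2-iodoethyl)-1,1,4a-trimethyl-6-methylidenedecahydronaphthalen-2-ol
Product: 14 (4aR,5R,8aR)-5-(2-iodoethyl)-1,1,4a-trimethyl-6-methylideneoctahydronaphthalen-2(1H)-one
Conditions: Dess–Martin periodinane, CH2Cl2, rt
Reagents that add atoms: none
Why: Dess–Martin oxidation converts the hindered secondary alcohol to the C3 ketone while the primary iodide and the 1,1‑disubstituted olefin stay untouched.

**Step 10**
Reactants: 7 (S,E)-9,10-epoxy-6,10-dimethylundec-5-en-1-yne (2 equiv); 14 (4aR,5R,8aR)-5-(2-iodoethyl)-1,1,4a-trimethyl-6-methylideneoctahydronaphthalen-2(1H)-one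
Product: 16 (4aR,5R,8aR)-5-[(3Z,7E)-10-[(2S)-3,3-dimethyloxiran-2-yl]-8-methyl-4-[(trimethylsilyl)methyl]deca-3,7-dien-1-yl]-1,1,4a-trimethyl-6-methylideneoctahydronaphthalen-2(1H)-one, via alkenylcopper 15 (not isolated)
Conditions: Me3SiCH2MgCl, CuBr·SMe2, Et2O–Me2S, −45 °C; 7, −45 → −20 °C; then 14, HMPA, P(OEt)3, −20 °C → rt
Reagents that add atoms: (trimethylsilyl)methylmagnesium chloride C[Si](C)(C)C[Mg]Cl; CuBr·SMe2 Br[Cu].CSC (copper of intermediate 15 only)
Why: Normant syn‑carbocupration puts CH2SiMe3 on the internal alkyne carbon (C8′) and copper on C9′ cis to it, and alkylation of the alkenylcopper by the primary iodide with retention forms C12–C9′ with C7′ trans to C12 (the geometry needed for natural C9′), while the organocopper species leave the ketone and the epoxide alone at low temperature.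

**Step 11**
Reactants: 16 (the epoxy allylsilane from step 10)
Product: 17 (4aR,5R,8aR)-5-{2-[(1S,4aR,6S,8aR)-6-hydroxy-5,5,8a-trimethyl-2-methylidenedecahydronaphthalen-1-yl]ethyl}-1,1,4a-trimethyl-6-methylideneoctahydronaphthalen-2(1H)-one
Conditions: MeAlCl2 (3 equiv), CH2Cl2, −94 → −78 °C; aqueous work‑up
Reagents that add atoms: none
Why: Second epoxy‑polyene bicyclization in the same Lewis‑acid/allylsilane manifold, now with the C9′ substituent trans to C7′, so chair–chair folding from the (S)‑epoxide gives 3′β‑OH, 5′α‑H, 10′β‑Me and an equatorial (β) side chain at C9′ (H‑9′ α), with the exocyclic olefin set by desilylation.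

**Step 12**
Reactants: 17 (the hydroxy ketone from step 11)
Product: 18 (4aR,5R,8aR)-5-{2-[(1S,4aR,6S,8aR)-6-acetoxy-5,5,8a-trimethyl-2-methylidenedecahydronaphthalen-1-yl]ethyl}-1,1,4a-trimethyl-6-methylideneoctahydronaphthalen-2(1H)-one (target)
Conditions: Ac2O, pyridine, DMAP (cat.), CH2Cl2, rt
Reagents that add atoms: acetic anhydride CC(=O)OC(C)=O
Why: DMAP‑catalysed acylation of the only hydroxyl gives the 3′β‑acetate without affecting any stereocentre.

**Compound list**
1 | geranyl acetate | CC(C)=CCC/C(C)=C/COC(C)=O | starting material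
2 | (S)-6,7-epoxygeranyl acetate | CC1(C)O[C@H]1CC/C(C)=C/COC(C)=O | intermediate
3 | (S)-6,7-epoxygeraniol | CC1(C)O[C@H]1CC/C(C)=C/CO | intermediate
4 | (S)-6,7-epoxygeranyl mesylate | CC1(C)O[C@H]1CC/C(C)=C/COS(C)(=O)=O | intermediate (not isolated)
5 | (S)-6,7-epoxygeranyl bromide | CC1(C)O[C@H]1CC/C(C)=C/CBr | intermediate
6 | (S,E)-(9,10-epoxy-6,10-dimethylundec-5-en-1-yn-1-yl)trimethylsilane | CC1(C)O[C@H]1CC/C(C)=C/CCC#C[Si](C)(C)C | intermediate (not isolated)
7 | (S,E)-9,10-epoxy-6,10-dimethylundec-5-en-1-yne | CC1(C)O[C@H]1CC/C(C)=C/CCC#C | intermediate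
8 | lithium acetylide of 7 | CC1(C)O[C@H]1CC/C(C)=C/CCC#C[Li] | intermediate (not isolated)
9 | (S,E)-11,12-epoxy-8,12-dimethyltridec-7-en-3-yn-1-ol | CC1(C)O[C@H]1CC/C(C)=C/CCC#CCCO | intermediate
10 | (S,3E,7E)-11,12-epoxy-8,12-dimethyl-4-[(trimethylsilyl)methyl]trideca-3,7-dien-1-ol | CC1(C)O[C@H]1CC/C(C)=C/CC/C(C[Si](C)(C)C)=C\CCO | intermediate
11 | methanesulfonate of 10 | CC1(C)O[C@H]1CC/C(C)=C/CC/C(C[Si](C)(C)C)=C\CCOS(C)(=O)=O | intermediate (not isolated)
12 | (S,3E,7E)-11,12-epoxy-1-iodo-8,12-dimethyl-4-[(trimethylsilyl)methyl]trideca-3,7-diene | CC1(C)O[C@H]1CC/C(C)=C/CC/C(C[Si](C)(C)C)=C\CCI | intermediate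
13 | (2S,4aR,5R,8aR)-5-(2-iodoethyl)-1,1,4a-trimethyl-6-methylidenedecahydronaphthalen-2-ol | C=C1CC[C@H]2C(C)(C)[C@@H](O)CC[C@]2(C)[C@@H]1CCI | intermediate
14 | (4aR,5R,8aR)-5-(2-iodoethyl)-1,1,4a-trimethyl-6-methylideneoctahydronaphthalen-2(1H)-one | C=C1CC[C@H]2C(C)(C)C(=O)CC[C@]2(C)[C@@H]1CCI | intermediate
15 | alkenylcopper from 7 (Cu on C9′, cis to CH2SiMe3) | CC1(C)O[C@H]1CC/C(C)=C/CC/C(C[Si](C)(C)C)=C/[Cu] | intermediate (not isolated)
16 | (4aR,5R,8aR)-5-[(3Z,7E)-10-[(2S)-3,3-dimethyloxiran-2-yl]-8-methyl-4-[(trimethylsilyl)methyl]deca-3,7-dien-1-yl]-1,1,4a-trimethyl-6-methylideneoctahydronaphthalen-2(1H)-one | CC1(C)O[C@H]1CC/C(C)=C/CC/C(C[Si](C)(C)C)=C/CC[C@@H]1C(=C)CC[C@H]2C(C)(C)C(=O)CC[C@]12C | intermediate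
17 | 3′β-hydroxy ketone (deacetyl target) | C=C1CC[C@H]2C(C)(C)C(=O)CC[C@]2(C)[C@@H]1CC[C@H]1C(=C)CC[C@H]2C(C)(C)[C@@H](O)CC[C@]12C | intermediate
18 | CNP0193500.1 | C=C1CC[C@H]2C(C)(C)C(=O)CC[C@]2(C)[C@@H]1CC[C@H]1C(=C)CC[C@H]2C(C)(C)[C@@H](OC(C)=O)CC[C@]12C | target

**Totals.** 12 steps in all; longest linear sequence 12 steps (1 → 18; alkyne 7 is made once and used in steps 5 and 10). Both decalins come from the same epoxide 2, so the minor enantiomer of 2 ends up mostly in diastereomers of 16–18 that can be separated.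

**Three steps most likely to fail**

Step 6 (the proposed new step). The silylmethyl Grignard reagent may be too hindered for the iron catalyst, or the epoxide may not survive. The fallback uses only known reactions, sets out from 7 and comes back at 10. Alkyne 7 is deprotonated with n‑BuLi and carboxylated with ClCO2Me to methyl (S,E)-10,11-epoxy-7,11-dimethyldodec-6-en-2-ynoate F1. Stereospecific syn conjugate addition of (Me3SiCH2)2CuLi at −78 °C (cuprate addition to an alkynoate) gives methyl (S,2E,6E)-10,11-epoxy-7,11-dimethyl-3-[(trimethylsilyl)methyl]dodeca-2,6-dienoate F2, with C‑4 cis to the ester. Reduction with i‑Bu2AlH gives the allylic alcohol (S,2E,6E)-10,11-epoxy-7,11-dimethyl-3-[(trimethylsilyl)methyl]dodeca-2,6-dien-1-ol F3. Treatment with CBr4/PPh3 gives the allylic bromide (S,2E,6E)-1-bromo-10,11-epoxy-7,11-dimethyl-3-[(trimethylsilyl)methyl]dodeca-2,6-diene F4. CuI‑catalysed SN2 coupling with (i‑PrO)Me2SiCH2MgCl gives (S,3E,7E)-11,12-epoxy-1-[isopropoxy(dimethyl)silyl]-8,12-dimethyl-4-[(trimethylsilyl)methyl]trideca-3,7-diene F5. Tamao oxidation (H2O2, KF, KHCO3) then gives 10.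

Step 8. The bicyclization of this olefin geometry with an allylsilane terminator has no direct precedent; the 9‑epi selectivity or the yield may be poor. The fallback switches to a radical cyclization with a methyl terminator, sets out from 9 and comes back at 13. The established methylmagnesiation (MeMgBr, Fe(acac)3) of 9 gives (S,3Z,7E)-11,12-epoxy-4,8,12-trimethyltrideca-3,7-dien-1-ol F6. Epoxide opening by trivalent titanium (Cp2TiCl made from Cp2TiCl2 and Mn, THF, rt) starts a radical bicyclization that ends by β‑hydride elimination to the exocyclic olefin, giving (2S,4aR,5R,8aR)-5-(2-hydroxyethyl)-1,1,4a-trimethyl-6-methylidenedecahydronaphthalen-2-ol F7. Selective Appel iodination of the primary hydroxyl (I2, PPh3, imidazole, 0 °C) gives 13.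

Step 10. Alkylation of an alkenylcopper with an unactivated iodide is slow and is done here on the most valuable intermediate. The fallback separates the two events, sets out from 7 and 14 and comes back at 16. The alkenylcopper 15 is quenched with I2 to give the isolable alkenyl iodide (S)-3-[(3E,7Z)-8-iodo-3-methyl-7-[(trimethylsilyl)methyl]octa-3,7-dien-1-yl]-2,2-dimethyloxirane F8. Iodide 14 is converted with Zn dust and LiCl to {2-[(1R,4aR,8aR)-5,5,8a-trimethyl-2-methylidene-6-oxodecahydronaphthalen-1-yl]ethyl}zinc iodide F9. Negishi coupling of F8 and F9 with Pd(PPh3)4 (zerovalent palladium) proceeds with retention of olefin geometry and gives 16.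

**Further compounds**
F1 | step 6 | methyl (S,E)-10,11-epoxy-7,11-dimethyldodec-6-en-2-ynoate | CC1(C)O[C@H]1CC/C(C)=C/CCC#CC(=O)OC
F2 | step 6 | methyl (S,2E,6E)-10,11-epoxy-7,11-dimethyl-3-[(trimethylsilyl)methyl]dodeca-2,6-dienoate | CC1(C)O[C@H]1CC/C(C)=C/CC/C(C[Si](C)(C)C)=C\C(=O)OC
F3 | step 6 | (S,2E,6E)-10,11-epoxy-7,11-dimethyl-3-[(trimethylsilyl)methyl]dodeca-2,6-dien-1-ol | CC1(C)O[C@H]1CC/C(C)=C/CC/C(C[Si](C)(C)C)=C\CO
F4 | step 6 | (S,2E,6E)-1-bromo-10,11-epoxy-7,11-dimethyl-3-[(trimethylsilyl)methyl]dodeca-2,6-diene | CC1(C)O[C@H]1CC/C(C)=C/CC/C(C[Si](C)(C)C)=C\CBr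
F5 | step 6 | (S,3E,7E)-11,12-epoxy-1-[isopropoxy(dimethyl)silyl]-8,12-dimethyl-4-[(trimethylsilyl)methyl]trideca-3,7-diene | CC1(C)O[C@H]1CC/C(C)=C/CC/C(C[Si](C)(C)C)=C\CC[Si](C)(C)OC(C)C
F6 | step 8 | (S,3Z,7E)-11,12-epoxy-4,8,12-trimethyltrideca-3,7-dien-1-ol | CC1(C)O[C@H]1CC/C(C)=C/CC/C(C)=C\CCO
F7 | step 8 | (2S,4aR,5R,8aR)-5-(2-hydroxyethyl)-1,1,4a-trimethyl-6-methylidenedecahydronaphthalen-2-ol | C=C1CC[C@H]2C(C)(C)[C@@H](O)CC[C@]2(C)[C@@H]1CCO
F8 | step 10 | (S)-3-[(3E,7Z)-8-iodo-3-methyl-7-[(trimethylsilyl)methyl]octa-3,7-dien-1-yl]-2,2-dimethyloxirane | CC1(C)O[C@H]1CC/C(C)=C/CC/C(C[Si](C)(C)C)=C/I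
F9 | step 10 | {2-[(1R,4aR,8aR)-5,5,8a-trimethyl-2-methylidene-6-oxodecahydronaphthalen-1-yl]ethyl}zinc iodide | C=C1CC[C@H]2C(C)(C)C(=O)CC[C@]2(C)[C@@H]1CC[Zn]I
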